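The readings stem from a simulated flask for an exercise, noise included.

You asked for a quick number on this flask, and the trap is to run the early rate out to 8.0 min. Each complex that reacts sets free a leaving ligand, and the scavenger can take up 0.300 equiv.

| flask | starting complex | incoming ligand | scavenger | remark | time |
|---|---|---|---|---|---|
| autumn | 0.041 M | 0.80 equiv (fed, over 2.5 min) | 0.30 equiv | run made earlier; the fed solution adds 0.50 times the starting volume |  |
| midnight | 0.16 M | 0.80 equiv (fed, over 2.5 min) | 0.30 equiv | run made earlier; the fed solution adds 0.50 times the starting volume |  |
| flask | 0.082 M | 0.800 equiv (fed, over 2.5 min) | 0.300 equiv | the fed solution adds 0.50 times the starting volume | 8.0 min |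

- autumn (time / min: starting complex / %, complex with three exchanged / %): 2.50: 92.2, 0.3; 5.00: 84.0, 0; 8.00: 72.8, 0; 10.0: 68.2, 0.8
- midnight (time / min: starting complex / %, complex with three exchanged / %): 2.50: 78.6, 0.9; 5.00: 59.1, 1.5; 8.00: 52.8, 0.6; 10.0: 50.7, 0.1

(scatter of a reading: 1 percentage point)

* part of the starting complex that has reacted at 8.0 min
* share of the unused incoming ligand that is free and not bound as idle adduct, at 8.0 min

- what is said of leaving ligand includes idle adduct
- amounts are per litre of the starting volume; all of the dose is in the solution fed
- what was read earlier has a scatter of 1 percentage point, one standard deviation
- on the list of suspects stand: complex with one exchanged + incoming ligand <-> leaving ligand + complex with two exchanged; leaving ligand + incoming ligand <-> idle adduct; complex with two exchanged + incoming ligand <-> leaving ligand + complex with three exchanged; scavenger + leaving ligand -> scavenged by-product; starting complex + incoming ligand <-> leaving ligand + complex with one exchanged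
- the earlier runs do not show how much of incoming ligand is bound; that part of a forecast is a guess

Read at 8.00 min, the autumn run stands at 0.907 and the midnight run at 1.57 in what I call turns, the fraction of the starting complex reacted divided by the scavenger's equivalents. Past one turn, the midnight run loses 6.3 percentage points between 5.00 min and 8.00 min, less than the 11 points of the more dilute autumn run.

This flask lies between them, and interpolating on the logarithm of concentration gives me 1.25 turns, so 37.4% reacted. That leaves 7.38% of the charge as leaving ligand beyond the scavenger's capacity, counting one exchange per reacted complex. If all of it sat as idle adduct, the free share would be 82.7%. That is a rough figure on this count, not a bound, and the free share stays a guess, as the runs do not show the binding.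

The forecast gives 38% reacted and 87% free, both above my figures, reading the midnight run as stalling “close to where 0.30 equiv of scavenger is exhausted”. The flask gives 38.4% reacted and 88.8% free, which is 1.28 turns against my 1.25.

    complex with one exchanged + incoming ligand ⇌ leaving ligand + complex with two exchanged (K = 0.410, k = 0.980 /M/min)
    leaving ligand + incoming ligand ⇌ idle adduct, settled at all times (K = 27.0 /M)
    complex with two exchanged + incoming ligand ⇌ leaving ligand + complex with three exchanged (K = 14.0, k = 0.650 /M/min)
    scavenger + leaving ligand → scavenged by-product (k = 270 /M/min)
    starting complex + incoming ligand ⇌ leaving ligand + complex with one exchanged (K = 2.50, k = 2.50 /M/min)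

At 3.44 min in this flask the half-life of the scavenger by its own step is 1.7 min, shorter than the 8.8 min of the starting complex by its forward step alone. At 8.0 min the scavenger of this flask, the limiting reagent, is down to 1.7% of its charge, less than the 62% of its charge of starting complex still there. For the neighbour flask with 0.21 M of starting complex and the same equivalents, extending my line past the midnight run gives 1.71 turns, so 51.2% reacted. The computed neighbour has 50.2% reacted, with 0% of its scavenger left.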